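How much ring stands in the violet flask at 2.0 h, and can any step taken then raise it?

| flask | substrate | activator | temperature | remark | time |
|---|---|---|---|---|---|
| violet | 2 M | 1.9 M | 25 °C | the very flask that is asked about, followed so far |  |
| green | 2 M | 2.8 M | 10 °C | run made earlier |  |
| flask | 2.0 M | 1.90 M | 25 °C |  | 2.0 h |

- violet (time / min: ring / %, substrate / %): 15.0: 13.1, 2.5; 30.0: 13.0, 2.1; 50.0: 13.0, 2.5; 60.0: 13.6, 1.6; 80.0: 13.3, 1.9; 90.0: 12.4, 1.9
- green (time / min: ring / %, substrate / %): 1.33: 4.4, 5.5; 2.00: 4.7, 2.5; 4.00: 4.8, 0; 6.00: 4.5, 0.4; 10.0: 4.0, 0.4; 15.0: 4.4, 0

(each reading ± 0.3 percentage points)

- percent here means substrate units held: one open dimer counts as two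
- ring that was removed still counts
- reactions considered so far: substrate + activator -> activated form; activated form -> ring; substrate + activated form -> open dimer; ring <-> isomer of the product; activated form -> decomposed reagent; substrate <-> dormant form

- dawn: at 2.0 h take out 90% of the ring then present, then wait 2.0 h
- winter: at 2.0 h raise the temperature by 20 K, then wait 2.0 h
- midnight: change nothing and wait 2.0 h more

1. ring, in percent of the substrate first charged, at 2.0 h
2. what to do for the largest gain in ring; "none" if nothing gains more than 2 percentage points (dawn / winter / midnight / none)
3. ring present, with what was taken out counted in, in percent of the substrate first charged, after dawn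
4. ring present, with what was taken out counted in, in percent of the substrate first charged, after winter

The fastest rung is read in the green run. There activator is charged above substrate, 1.40 to one, so falling substrate meets an excess of activator (pseudo-first-order), and over one short stretch between neighbouring readings its rate is integrated here as an exponential, for that stretch and no further. Substrate reads 5.5% at 1.33 min and 2.5% at 2.00 min, which gives a read half-life of 0.589 min at 10 °C, with the scatter of those two readings.

On the next rung stands ring: the green run already reads 4.4% at 1.33 min and still 4.4% at 15.0 min, so ring is up as soon as substrate is down.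

The slowest rung shows no motion. Violet ring stays level from 15.0 min to 90.0 min, with a mean of 13.1%. The asked time lies later than the last violet reading, so this reckoning expects that mean at 2.0 h and no gain from midnight.

The violet flask at rest is therefore a count. Its activator is the limiting reagent, charged at 0.950 of the substrate. The ring yield per activator, ring at rest divided by the activator charged, both as fractions of the substrate charge, is 13.8%. The other 86.2% of the activator charged does not appear as ring in these readings.

Green, short of substrate, holds a mean ring of 4.47% per substrate charged, about a third of the violet yield, but green differs from violet in activator as well as in temperature, so this ratio is a hint about heat and no measure of it. One listed step that needs no activator is the exchange of ring with isomer of the product, which runs both ways, and level ring in the violet flask fits that exchange standing at balance, although isomer is not read. On that view, dawn lets isomer refill ring, and winter moves the balance in a direction that the readings do not show. This reckoning leans to winter on the green hint, with dawn second, as a judgement, and puts no number on either.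

The forecast gave 13% at the asked time, 13% after dawn and 12.9% after winter, and chose none, saying “no such movement is visible”; the reckoning here parts from it on winter.

The flask gives 13.1%, and the best choice is winter: it gains 13 percentage points and reaches 26.3%, against 7.9 points for dawn, which reaches 21.0%, and 0 points for midnight.

    substrate + activator → activated form (k = 0.0878 M⁻¹ s⁻¹, Ea = 58.0 kJ mol⁻¹)
    activated form → ring (k = 0.0179 s⁻¹, Ea = 92.0 kJ mol⁻¹)
    substrate + activated form → open dimer (k = 0.00268 M⁻¹ s⁻¹, Ea = 51.0 kJ mol⁻¹)
    ring ⇌ isomer of the product (K = 2.00, k = 0.182 s⁻¹, Ea = 75.0 kJ mol⁻¹, ΔH = −55.0 kJ mol⁻¹)
    activated form → decomposed reagent (k = 0.0242 s⁻¹, Ea = 76.0 kJ mol⁻¹)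
    substrate ⇌ dormant form (K = 0.305, k = 0.00642 s⁻¹, Ea = 75.0 kJ mol⁻¹, ΔH = 11.0 kJ mol⁻¹)
    (constants at 25 °C)

In the violet flask at 120 min, activator stands at 0% of its charge and isomer of the product at 26.3%, and ring is still 13.1% at 1200 min. The same count goes to the neighbour charged with 1.1 M of activator at the violet temperature. That neighbour holds 0.550 of activator per substrate, so the yield of 13.8% gives 7.56% ring. At 120 min its activator stands at 0% of its charge and its substrate at 32.2%. The neighbour's ring comes out at 7.37%.

(The data were computed from invented constants, and the scatter is random.)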